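**Retrosynthetic overview**
1. 12 ⇒ 10: the seven O-benzyl groups come off and Bu4N+ is swapped for H+ at the very end, so the acid-labile free sulfuric half-esters exist only in the last operation.
2. 10 ⇒ 7 (key disconnection): both aryl C–O(SO3−) bonds are cut at carbon. Each C–Br becomes C–Mg and takes an intact OSO3− unit from peroxydisulfate.
3. 7 ⇒ 4 + 2 × 2: both biaryl bonds come from one double Negishi coupling, in which C–I reacts and C–Br is kept as the handle.
4. 2 ⇐ 1 and 4 ⇐ 3 by iodination. No ring is built: rings A and C (from 1) and ring B (from 3) are bought as benzene rings and joined A–B–C in step 3.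

Assumption: the SMILES holds no stereocentre and no axis descriptor, so no configuration has to be set; the two hindered biaryl axes stay unassigned and any rotamer mixture is carried through unseparated.

**Step 1**
Reactants: 1 1,3-bis(benzyloxy)-5-bromobenzene
Product: 2 1,5-bis(benzyloxy)-3-bromo-2-iodobenzene
Conditions: NIS (1.05 equiv), CF3CO2H (10 mol%), MeCN, 0 °C to rt, dark
Reagents that add atoms: N-iodosuccinimide, O=C1CCC(=O)N1I
Why: Electrophilic aromatic iodination of a 5-substituted resorcinol diether goes para to one OBn and ortho to the 5-substituent rather than into the crowded slot between the two OBn groups, so iodine enters next to Br; no stereocentre is formed.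

**Step 2**
Reactants: 3 1,3,5-tris(benzyloxy)benzene
Product: 4 1,3,5-tris(benzyloxy)-2,4-diiodobenzene
Conditions: NIS (2.05 equiv), CH2Cl2–MeCN, 0 °C to rt, dark
Reagents that add atoms: N-iodosuccinimide, O=C1CCC(=O)N1I
Why: This is a twofold electrophilic aromatic iodination of a phloroglucinol triether whose three free positions are equivalent, and each iodine slows and crowds the next substitution, so the stoichiometry stops the reaction at the diiodide, which is purified by crystallisation.

**Step 3**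
Reactants: 2 1,5-bis(benzyloxy)-3-bromo-2-iodobenzene (2.5 equiv), 4 1,3,5-tris(benzyloxy)-2,4-diiodobenzene
Product: 7 1,3,5-tris(benzyloxy)-2,4-bis[2,4-bis(benzyloxy)-6-bromophenyl]benzene, via arylmagnesium chloride 5 (not isolated), via arylzinc chloride 6 (not isolated)
Conditions: 2, iPrMgCl·LiCl, THF, −30 °C; ZnCl2, −30 °C to rt; then 4, PdCl2(IPent)(3-chloropyridine) (5 mol%; IPent = 1,3-bis[2,6-di(pentan-3-yl)phenyl]imidazol-2-ylidene), THF–NMP, rt to 45 °C
Reagents that add atoms: none
Why: Iodine–magnesium exchange takes C–I over C–Br, zinc is brought in before the ortho-bromo Grignard can collapse to an aryne, and in the double Negishi coupling zerovalent palladium on a bulky carbene ligand (a catalyst type established for tetra-ortho-substituted biaryls near room temperature) inserts into the C–I bonds of 4 far faster than into the hindered C–Br bonds; the two new axes are not controlled.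

**Step 4**
Reactants: 7 1,3,5-tris(benzyloxy)-2,4-bis[2,4-bis(benzyloxy)-6-bromophenyl]benzene
Product: 10 bis(tetrabutylammonium) 1,3,5-tris(benzyloxy)-2,4-bis[2,4-bis(benzyloxy)-6-(sulfonatooxy)phenyl]benzene, via dilithio terphenyl 8 (not isolated), via bis(chloromagnesio) terphenyl 9 (not isolated)
Conditions: nBuLi (2.1 equiv), THF, −78 °C, 15 min; MgCl2·LiCl (0.5 M in THF, 2.5 equiv), −78 to −30 °C; (Bu4N)2S2O8 (3 equiv, vacuum-dried, in CH2Cl2), −40 to 0 °C; pH 7 phosphate buffer, silica (CH2Cl2–MeOH)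
Reagents that add atoms: bis(tetrabutylammonium) peroxydisulfate, CCCC[N+](CCCC)(CCCC)CCCC.CCCC[N+](CCCC)(CCCC)CCCC.[O-]S(=O)(=O)OOS(=O)(=O)[O-]
Why: Proposed new method: electrophilic sulfooxylation of an aryl Grignard reagent, in which the C–Mg carbon attacks one peroxide oxygen of S2O8(2−) (SN2 at oxygen into the weak O–O σ*, with Mg2+ bridging to a sulfonyl oxygen in a five-membered transition state, attack at the anionic sulfur being disfavoured) and expels sulfate, so each aryl C–O bond forms with its OSO3− group already attached and only at the carbon that carried Br, a position meta to both ring oxygens that no innate arene oxidation would reach; the closest known reaction types are the Elbs persulfate oxidation (a phenolate ring carbon displacing sulfate from the same peroxide oxygen) and the oxygenation of aryl Grignard and aryllithium reagents by peresters or bis(trimethylsilyl) peroxide, only chloride salts are present so no bromide can be oxidised, and no stereocentre is formed.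

**Step 5**
Reactants: 10 bis(tetrabutylammonium) 1,3,5-tris(benzyloxy)-2,4-bis[2,4-bis(benzyloxy)-6-(sulfonatooxy)phenyl]benzene
Product: 12 2,4-bis[2,4-dihydroxy-6-(sulfooxy)phenyl]benzene-1,3,5-triol, via debenzylated bis(tetrabutylammonium) salt 11 (not isolated)
Conditions: H2 (1 atm), Pd/C (10 wt%), MeOH–THF, rt; filter under Ar, concentrate; then HN(SO2CF3)2 (2.0 equiv), H2O, 0 °C, CH2Cl2 washes, freeze-dry the aqueous phase, store at −20 °C
Reagents that add atoms: none
Why: Catalytic hydrogenolysis of benzyl aryl ethers under neutral conditions leaves aryl sulfate monoester anions untouched, and the ion-pair metathesis works because Bu4N+ leaves for CH2Cl2 with the lipophilic N(SO2CF3)2− anion while the very hydrophilic acid 12 stays in the cold water; no stereocentre is touched.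

**Compound list**
1 | 1,3-bis(benzyloxy)-5-bromobenzene | Brc1cc(OCc2ccccc2)cc(OCc2ccccc2)c1 | starting material
2 | 1,5-bis(benzyloxy)-3-bromo-2-iodobenzene | Brc1cc(OCc2ccccc2)cc(OCc2ccccc2)c1I | intermediate
3 | 1,3,5-tris(benzyloxy)benzene | c1(OCc2ccccc2)cc(OCc2ccccc2)cc(OCc2ccccc2)c1 | starting material
4 | 1,3,5-tris(benzyloxy)-2,4-diiodobenzene | Ic1c(OCc2ccccc2)cc(OCc2ccccc2)c(I)c1OCc1ccccc1 | intermediate
5 | [2,4-bis(benzyloxy)-6-bromophenyl]magnesium chloride (LiCl complex, not isolated) | Brc1cc(OCc2ccccc2)cc(OCc2ccccc2)c1[Mg]Cl | intermediate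
6 | [2,4-bis(benzyloxy)-6-bromophenyl]zinc chloride (not isolated) | Brc1cc(OCc2ccccc2)cc(OCc2ccccc2)c1[Zn]Cl | intermediate
7 | 1,3,5-tris(benzyloxy)-2,4-bis[2,4-bis(benzyloxy)-6-bromophenyl]benzene | Brc1cc(OCc2ccccc2)cc(OCc2ccccc2)c1-c1c(OCc2ccccc2)cc(OCc2ccccc2)c(-c2c(Br)cc(OCc3ccccc3)cc2OCc2ccccc2)c1OCc1ccccc1 | intermediate
8 | 1,3,5-tris(benzyloxy)-2,4-bis[2,4-bis(benzyloxy)-6-lithiophenyl]benzene (not isolated) | [Li]c1cc(OCc2ccccc2)cc(OCc2ccccc2)c1-c1c(OCc2ccccc2)cc(OCc2ccccc2)c(-c2c([Li])cc(OCc3ccccc3)cc2OCc2ccccc2)c1OCc1ccccc1 | intermediate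
9 | 1,3,5-tris(benzyloxy)-2,4-bis[2,4-bis(benzyloxy)-6-(chloromagnesio)phenyl]benzene (not isolated) | Cl[Mg]c1cc(OCc2ccccc2)cc(OCc2ccccc2)c1-c1c(OCc2ccccc2)cc(OCc2ccccc2)c(-c2c([Mg]Cl)cc(OCc3ccccc3)cc2OCc2ccccc2)c1OCc1ccccc1 | intermediate
10 | bis(tetrabutylammonium) 1,3,5-tris(benzyloxy)-2,4-bis[2,4-bis(benzyloxy)-6-(sulfonatooxy)phenyl]benzene | CCCC[N+](CCCC)(CCCC)CCCC.CCCC[N+](CCCC)(CCCC)CCCC.[O-]S(=O)(=O)Oc1cc(OCc2ccccc2)cc(OCc2ccccc2)c1-c1c(OCc2ccccc2)cc(OCc2ccccc2)c(-c2c(OS(=O)(=O)[O-])cc(OCc3ccccc3)cc2OCc2ccccc2)c1OCc1ccccc1 | intermediate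
11 | bis(tetrabutylammonium) 2,4-bis[2,4-dihydroxy-6-(sulfonatooxy)phenyl]benzene-1,3,5-triol (not isolated) | CCCC[N+](CCCC)(CCCC)CCCC.CCCC[N+](CCCC)(CCCC)CCCC.[O-]S(=O)(=O)Oc1cc(O)cc(O)c1-c1c(O)cc(O)c(-c2c(O)cc(O)cc2OS(=O)(=O)[O-])c1O | intermediate
12 | 2,4-bis[2,4-dihydroxy-6-(sulfooxy)phenyl]benzene-1,3,5-triol | O=S(=O)(O)Oc1cc(O)cc(O)c1-c1c(O)cc(O)c(-c2c(O)cc(O)cc2OS(=O)(=O)O)c1O | target

**Totals**
Total step count: 5. Longest linear sequence: 4 (1 → 2 → 7 → 10 → 12; the branch 3 → 4 → 7 is equally long).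

**Three steps most likely to fail**

(a) Step 4, the proposed new C–O bond formation.
- Risks: single-electron transfer from C–Mg to persulfate would give an aryl radical that picks up H from THF or a neighbouring OCH2Ph, leading to the debrominated arene. Residual water in the persulfate salt could protonate the Grignard. Reaction could also stop after one of the two sites.
- Fallback with known chemistry: it sets out from 8 and comes back to the route at 10.
- 8 is trapped with B(OMe)3 and hydrolysed with 1 M HCl to the bis(boronic acid) F1.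
- Oxidation with H2O2/NaOH gives the diphenol F2, the C–O bond arising from the 1,2-aryl shift from boron to oxygen.
- Sulfation with SO3·pyridine in pyridine gives the bis(pyridinium) disulfate F3.
- Cation exchange with Bu4NOH (2 equiv) then delivers 10.

(b) Step 3, the double tetra-ortho Negishi coupling in the presence of C–Br.
- Risks: the reaction may stall after the first coupling, palladium may insert competitively into C–Br and cause oligomerisation, or the zinc reagent may be protonated.
- Fallback: it sets out from 5 and comes back to the route at 7.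
- 5 is quenched with 2-isopropoxy-4,4,5,5-tetramethyl-1,3,2-dioxaborolane (1 M HCl work-up) to give the isolable, purifiable pinacol boronate F4.
- F4 (2.5 equiv) is then joined to 4 by Suzuki–Miyaura coupling (Pd(OAc)2, SPhos, K3PO4, toluene–H2O, 70 °C).

(c) Step 5, global debenzylation and release of the free acid.
- Risks: Bu4N+ may not separate cleanly from the polar dianion, the half-esters may suffer acid-catalysed loss of sulfate during concentration, and the polyphenol may oxidise in air.
- Fallback: it sets out from 10, changes the order of events, and comes back at 12.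
- The cation is swapped first, at the lipophilic stage. NaBPh4 (2 equiv) in MeOH precipitates the ammonium ion and leaves the disodium heptabenzyl disulfate F5.
- Hydrogenolysis (H2, Pd/C, MeOH–H2O) gives the stable, isolable disodium salt F6.
- The acid is released only when needed, with exactly 2.0 equiv of HCl at 0 °C followed by Sephadex LH-20 desalting in MeOH.

**Further compounds**
F1 | step 4 | 1,3,5-tris(benzyloxy)-2,4-bis[2,4-bis(benzyloxy)-6-boronophenyl]benzene | OB(O)c1cc(OCc2ccccc2)cc(OCc2ccccc2)c1-c1c(OCc2ccccc2)cc(OCc2ccccc2)c(-c2c(B(O)O)cc(OCc3ccccc3)cc2OCc2ccccc2)c1OCc1ccccc1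
F2 | step 4 | 1,3,5-tris(benzyloxy)-2,4-bis[2,4-bis(benzyloxy)-6-hydroxyphenyl]benzene | Oc1cc(OCc2ccccc2)cc(OCc2ccccc2)c1-c1c(OCc2ccccc2)cc(OCc2ccccc2)c(-c2c(O)cc(OCc3ccccc3)cc2OCc2ccccc2)c1OCc1ccccc1
F3 | step 4 | bis(pyridinium) 1,3,5-tris(benzyloxy)-2,4-bis[2,4-bis(benzyloxy)-6-(sulfonatooxy)phenyl]benzene | c1cc[nH+]cc1.c1cc[nH+]cc1.[O-]S(=O)(=O)Oc1cc(OCc2ccccc2)cc(OCc2ccccc2)c1-c1c(OCc2ccccc2)cc(OCc2ccccc2)c(-c2c(OS(=O)(=O)[O-])cc(OCc3ccccc3)cc2OCc2ccccc2)c1OCc1ccccc1
F4 | step 3 | 2-[2,4-bis(benzyloxy)-6-bromophenyl]-4,4,5,5-tetramethyl-1,3,2-dioxaborolane | Brc1cc(OCc2ccccc2)cc(OCc2ccccc2)c1B1OC(C)(C)C(C)(C)O1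
F5 | step 5 | disodium 1,3,5-tris(benzyloxy)-2,4-bis[2,4-bis(benzyloxy)-6-(sulfonatooxy)phenyl]benzene | [Na+].[Na+].[O-]S(=O)(=O)Oc1cc(OCc2ccccc2)cc(OCc2ccccc2)c1-c1c(OCc2ccccc2)cc(OCc2ccccc2)c(-c2c(OS(=O)(=O)[O-])cc(OCc3ccccc3)cc2OCc2ccccc2)c1OCc1ccccc1
F6 | step 5 | disodium 2,4-bis[2,4-dihydroxy-6-(sulfonatooxy)phenyl]benzene-1,3,5-triol | [Na+].[Na+].[O-]S(=O)(=O)Oc1cc(O)cc(O)c1-c1c(O)cc(O)c(-c2c(O)cc(O)cc2OS(=O)(=O)[O-])c1O
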